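A direct plan would annulate ring B onto a 3,3-dimethylcyclohexanone (Michael addition, aldol closure) to the racemic octalone A1, set the cis junction by cuprate methylation, and add C11 and the C8 methyl to reach the silyl-protected aldehyde A2. A farnesyl-metal would then be added to A2 to give carbinol A3, which would be deoxygenated. Its weakest steps would be:
- the resolution of A1 through a stoichiometric chiral auxiliary adduct: two steps and a diastereomer separation that form no bond of the target and discard half of the material;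
- the alkoxymethylation, silylation, debenzylation and oxidation run that leads to A2: protecting-group and oxidation-state traffic whose only net result is one CH2 presented as CHO;
- the joining of the chain by carbonyl addition: it creates a C11 carbinol stereocentre that must be erased by a xanthate/tin hydride reduction on the most advanced intermediate, next to three trisubstituted olefins.

**Plan of the new route.** The retrosynthesis cuts C12–C13 (sp3–sp2 coupling), then C9–C11 and C8–O (anti addition across a C8=C9 olefin), then the C3 carbonyl, then C1–C10 by a retro-oxy-Cope shift that re-forms C3–C8, and last C4–C5/C3–C8 by a Diels–Alder disconnection. Ring B is the six-membered ring of the starting enone; ring A is closed second, C4–C5 by the cycloaddition and C1–C10 by the [3,3] shift. The enabling feature is that C1–C10 lies between C2–C3 of ring A and C9–C8 of ring B: a cis-decalin with a C3 carbonyl and a C8=C9 olefin is the Cope isomer of a bicyclo[2.2.2]octene in which C3 and C8 are bonded. That olefin then delivers the C8 carbinol and the C9 side chain. The absolute configuration comes from one catalytic cycloaddition (no resolution), no protecting group is used, and the chain is joined by a cross-coupling that creates no stereocentre and needs no deoxygenation. The price is one excised carbon (step 3) and one removed oxygen (step 7), both early.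

Key step: step 6

Remark: locants are those of the target skeleton (ring A: C1–C5 and C10; ring B: C5–C10; C11 and C12 on C9; chain C13–C22); the target is taken as drawn, with H-5 and CH3-10 cis (β face), 8α-OH and 9β-CH2.
Assumption: the (5S)-imidazolidinone is taken to shield the same dienophile face as it does with cyclohexa-1,3-diene; if the sense proves opposite, the (5R)-catalyst is used without other change.

Step 1
Reactants: 1 3-methylcyclohex-2-en-1-one
Product: 3 1,3-dimethylcyclohexa-1,3-diene, via 1,3-dimethylcyclohex-2-en-1-ol 2 (not isolated)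
Conditions: MeLi (1.2 equiv), Et2O, −78 → 0 °C; H2O; then p-TsOH·H2O (2 mol %), pentane, rt
Reagents that add atoms: methyllithium ([Li]C)
Why: 1,2-Addition of methyllithium followed by acid-catalysed dehydration through the symmetrical dimethylallyl cation should give the conjugated endocyclic diene under thermodynamic control, and no stereocentre is formed.

Step 2
Reactants: 3 1,3-dimethylcyclohexa-1,3-diene; 4 prop-2-enal (acrolein)
Product: 5 (1R,2R,4R)-1,5-dimethylbicyclo[2.2.2]oct-5-ene-2-carbaldehyde
Conditions: (5S)-5-benzyl-2,2,3-trimethylimidazolidin-4-one hydrochloride (10 mol %), MeCN/H2O (95:5), 0 °C → rt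
Reagents that add atoms: none
Why: In this iminium-catalysed Diels–Alder reaction the β-carbon of the dienophile (C4) should bond to the unsubstituted diene terminus C5, the only mode that leaves an allyl cation stabilised by both methyl groups, so the formyl-bearing carbon C3 ends next to the methylated bridgehead C8; the endo transition state and the benzyl group of the catalyst, which shields one dienophile face, fix the two bridgeheads C5 and C8.

Step 3
Reactants: 5 (1R,2R,4R)-1,5-dimethylbicyclo[2.2.2]oct-5-ene-2-carbaldehyde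
Product: 7 (1R,4R)-1,5-dimethylbicyclo[2.2.2]oct-5-en-2-one, via enamine 6 (not isolated)
Conditions: piperidine (1.5 equiv), p-TsOH (1 mol %), toluene, 4 Å MS, 40 °C; then CuCl (10 mol %), O2 (1 atm), MeCN, rt
Reagents that add atoms: dioxygen (O=O)
Why: Enamine formation and copper-catalysed aerobic cleavage of the enamine C=C bond should shorten the aldehyde by one carbon to the ketone without touching the trisubstituted ring olefin or the bridgeheads, and the C3 stereocentre of 5, which is not needed, disappears.

Step 4
Reactants: 7 (1R,4R)-1,5-dimethylbicyclo[2.2.2]oct-5-en-2-one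
Product: 9 (1R,4S)-1,3,3,5-tetramethylbicyclo[2.2.2]oct-5-en-2-one, via monomethyl ketone 8 (not isolated)
Conditions: KOt-Bu (3 equiv), MeI (5 equiv), THF, 0 °C → rt
Reagents that add atoms: iodomethane (CI)
Why: Exhaustive enolate methylation can occur only at C4, the single enolisable position because the other α-carbon is the quaternary bridgehead C8, and it builds the gem-dimethyl carbon without creating a stereocentre.

Step 5
Reactants: 9 (1R,4S)-1,3,3,5-tetramethylbicyclo[2.2.2]oct-5-en-2-one
Product: 10 (1R,2S,4S)-2-ethenyl-1,3,3,5-tetramethylbicyclo[2.2.2]oct-5-en-2-ol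
Conditions: CH2=CHMgBr (2 equiv), CeCl3 (2 equiv, dried), THF, −78 → 0 °C; H2O
Reagents that add atoms: vinylmagnesium bromide (C=C[Mg]Br)
Why: In this organocerium 1,2-addition to a hindered, non-enolisable ketone the reagent should approach from the side of the C9=C10 bridge, whose single sp2 C–H shields less than the CH2 groups of the ethano bridge, so the vinyl group (C1, C2) ends syn to that olefin as the rearrangement requires.

Step 6
Reactants: 10 (1R,2S,4S)-2-ethenyl-1,3,3,5-tetramethylbicyclo[2.2.2]oct-5-en-2-ol
Product: 13 (4aR,8aS)-1,1,4a,6-tetramethyl-3,4,4a,7,8,8a-hexahydronaphthalen-2(1H)-one, via potassium alkoxide 11 (not isolated), via potassium enolate 12 (not isolated)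
Conditions: KH (1.5 equiv), 18-crown-6 (1.5 equiv), THF, 0 → 50 °C; H2O
Reagents that add atoms: none
Why: Deprotonation gives alkoxide 11, in which the oxyanion weakens the C3–C8 bond of the 3-oxido-1,5-diene C1=C2–C3(O−)–C8–C9=C10, so that a concerted suprafacial [3,3] sigmatropic shift (anionic oxy-Cope rearrangement) should take place near room temperature and be made irreversible by formation of enolate 12. The closest known reaction type is the anionic oxy-Cope rearrangement of 2-vinylbicyclo[2.2.2]oct-5-en-2-olates to cis-fused octalinones. Ring A is closed by the new C1–C10 bond while the C3–C8 bond of the cage is cut; the closure is sigmatropic, through the boat-shaped six-centre transition state that the cage enforces. The only new stereocentre is C10: C1 can reach it only on the face of the C9=C10 bridge that looks toward the carbinol bridge, the face on which C4 is already bonded to C5, so CH3-10 and H-5 must end cis, and C5 itself (the bridgehead set in step 2) is not touched. The step needs the vinyl group syn to the C9=C10 bridge, which step 5 secures (the anti epimer cannot rearrange), and it needs the new double bond to appear as C8=C9 with the methyl on C8, which the bridgehead methyl secures.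

Step 7
Reactants: 13 (4aR,8aS)-1,1,4a,6-tetramethyl-3,4,4a,7,8,8a-hexahydronaphthalen-2(1H)-one
Product: 15 (4aR,8aR)-1,1,4a,6-tetramethyl-1,2,3,4,4a,7,8,8a-octahydronaphthalene, via hydrazone 14 (not isolated)
Conditions: N2H4·H2O (10 equiv), KOH (5 equiv), diethylene glycol, 130 °C, then 200 °C
Reagents that add atoms: none
Why: Wolff–Kishner reduction (Huang-Minlon conditions) should remove the C3 carbonyl that the rearrangement needed; C4 is quaternary and C5 is not α to the carbonyl, so the ring fusion cannot epimerise, and the isolated trisubstituted olefin is stable to base.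

Step 8
Reactants: 15 (4aR,8aR)-1,1,4a,6-tetramethyl-1,2,3,4,4a,7,8,8a-octahydronaphthalene
Product: 16 (1R,2R,4aR,8aS)-1-bromo-2,5,5,8a-tetramethyldecahydronaphthalen-2-ol
Conditions: NBS (1.1 equiv), DMSO/H2O (10:1), 0 °C → rt
Reagents that add atoms: N-bromosuccinimide (O=C1CCC(=O)N1Br); water (O)
Why: In this bromohydrin formation the bromonium ion should form on the β face of C8=C9, anti to the pseudo-axial C1 methylene of the folded cis-octalin, and water should open it at the tertiary C8 from the α face in a trans-diaxial sense, which sets 8α-OH/8β-CH3 and leaves bromine on C9 (Markovnikov, anti addition).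

Step 9
Reactants: 16 (1R,2R,4aR,8aS)-1-bromo-2,5,5,8a-tetramethyldecahydronaphthalen-2-ol
Product: 17 (1R,2R,4aR,8aS)-2,5,5,8a-tetramethyl-1-[2-(4,4,5,5-tetramethyl-1,3,2-dioxaborolan-2-yl)ethyl]decahydronaphthalen-2-ol
Conditions: 4,4,5,5-tetramethyl-2-vinyl-1,3,2-dioxaborolane (5 equiv), (Me3Si)3SiH (1.3 equiv, slow addition), 2,2'-azobis(2-methylpropionitrile) (10 mol %), PhCF3, 80 °C
Reagents that add atoms: 4,4,5,5-tetramethyl-2-vinyl-1,3,2-dioxaborolane (C=CB1OC(C)(C)C(C)(C)O1)
Why: In this tin-free Giese radical addition the silyl radical abstracts bromine and the secondary C9 radical should add to the unsubstituted carbon of the vinylboronate (α-boryl radical, then hydrogen transfer from the silane), taking the acceptor axially on the β face, anti to the two flanking axial bonds C10–C1 and C8–O, so that C11 ends trans to O-8 and cis to CH3-10 while the free tertiary hydroxyl stays inert.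

Step 10
Reactants: 18 (2E)-1-bromo-3,7-dimethylocta-2,6-diene (geranyl bromide)
Product: 20 (5E)-6,10-dimethylundeca-5,9-dien-1-yne, via silylated enyne 19 (not isolated)
Conditions: MeC≡CSiMe3 (1.3 equiv), n-BuLi (1.25 equiv), THF, −78 → −20 °C; 18, −78 °C → rt; then K2CO3 (cat.), MeOH, rt
Reagents that add atoms: 1-(trimethylsilyl)propyne (CC#C[Si](C)(C)C)
Why: The lithiated silylpropyne should displace the primary allylic bromide at its unsubstituted carbon without touching the E olefin, and methanolysis removes the alkyne silyl group.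

Step 11
Reactants: 20 (5E)-6,10-dimethylundeca-5,9-dien-1-yne
Product: 22 (1E,5E)-1-iodo-2,6,10-trimethylundeca-1,5,9-triene, via alkenylalane 21 (not isolated)
Conditions: Me3Al (2.5 equiv), Cp2ZrCl2 (25 mol %), CH2Cl2, 0 °C → rt; then I2, THF, −30 → 0 °C
Reagents that add atoms: trimethylaluminium (C[Al](C)C); iodine (II)
Why: Zirconium-catalysed syn-carboalumination of the terminal alkyne (Negishi carboalumination) places the methyl on the internal carbon and aluminium on the terminus, and iodinolysis with retention should give the E trisubstituted alkenyl iodide that holds C13=C14.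

Step 12
Reactants: 17 boronate (as named in step 9); 22 (1E,5E)-1-iodo-2,6,10-trimethylundeca-1,5,9-triene
Product: 23 (1R,2R,4aR,8aS)-2,5,5,8a-tetramethyl-1-[(3E,7E)-4,8,12-trimethyltrideca-3,7,11-trien-1-yl]decahydronaphthalen-2-ol (target)
Conditions: Pd(OAc)2 (5 mol %), 2-dicyclohexylphosphino-2',6'-diisopropoxybiphenyl (10 mol %), K3PO4 (3 equiv), toluene/H2O (10:1), 80 °C
Reagents that add atoms: none
Why: Suzuki–Miyaura coupling of the primary alkylboronate with the alkenyl iodide should form C12–C13 with retention of the E geometry, it creates no stereocentre at the joint, and the tertiary alcohol needs no protection.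

**Compound list**
1 | 3-methylcyclohex-2-en-1-one | CC1=CC(=O)CCC1 | starting material
2 | 1,3-dimethylcyclohex-2-en-1-ol (racemic) | CC1=CC(C)(O)CCC1 | intermediate
3 | 1,3-dimethylcyclohexa-1,3-diene | CC1=CC(C)=CCC1 | intermediate
4 | prop-2-enal (acrolein) | C=CC=O | starting material
5 | (1R,2R,4R)-1,5-dimethylbicyclo[2.2.2]oct-5-ene-2-carbaldehyde | O=C[C@@H]1C[C@H]2CC[C@]1(C)C=C2C | intermediate
6 | 1-{[(1R,4R)-1,5-dimethylbicyclo[2.2.2]oct-5-en-2-ylidene]methyl}piperidine | C(N1CCCCC1)=C1C[C@H]2CC[C@]1(C)C=C2C | intermediate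
7 | (1R,4R)-1,5-dimethylbicyclo[2.2.2]oct-5-en-2-one | O=C1C[C@H]2CC[C@]1(C)C=C2C | intermediate
8 | (1R,4R)-1,3,5-trimethylbicyclo[2.2.2]oct-5-en-2-one (C3 epimers) | O=C1C(C)[C@H]2CC[C@]1(C)C=C2C | intermediate
9 | (1R,4S)-1,3,3,5-tetramethylbicyclo[2.2.2]oct-5-en-2-one | O=C1C(C)(C)[C@H]2CC[C@]1(C)C=C2C | intermediate
10 | (1R,2S,4S)-2-ethenyl-1,3,3,5-tetramethylbicyclo[2.2.2]oct-5-en-2-ol | O[C@@]1(C=C)C(C)(C)[C@H]2CC[C@]1(C)C=C2C | intermediate
11 | potassium (1R,2S,4S)-2-ethenyl-1,3,3,5-tetramethylbicyclo[2.2.2]oct-5-en-2-olate | [K+].[O-][C@@]1(C=C)C(C)(C)[C@H]2CC[C@]1(C)C=C2C | intermediate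
12 | potassium (4aR,8aS)-1,1,4a,6-tetramethyl-1,4,4a,7,8,8a-hexahydronaphthalen-2-olate | CC1=C[C@@]2(C)CC=C([O-])C(C)(C)[C@H]2CC1.[K+] | intermediate
13 | (4aR,8aS)-1,1,4a,6-tetramethyl-3,4,4a,7,8,8a-hexahydronaphthalen-2(1H)-one | CC1=C[C@@]2(C)CCC(=O)C(C)(C)[C@H]2CC1 | intermediate
14 | [(4aR,8aS)-1,1,4a,6-tetramethyl-3,4,4a,7,8,8a-hexahydronaphthalen-2(1H)-ylidene]hydrazine | CC1=C[C@@]2(C)CCC(=NN)C(C)(C)[C@H]2CC1 | intermediate
15 | (4aR,8aR)-1,1,4a,6-tetramethyl-1,2,3,4,4a,7,8,8a-octahydronaphthalene | CC1=C[C@@]2(C)CCCC(C)(C)[C@H]2CC1 | intermediate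
16 | (1R,2R,4aR,8aS)-1-bromo-2,5,5,8a-tetramethyldecahydronaphthalen-2-ol | Br[C@@H]1[C@@]2(C)CCCC(C)(C)[C@H]2CC[C@@]1(C)O | intermediate
17 | (1R,2R,4aR,8aS)-2,5,5,8a-tetramethyl-1-[2-(4,4,5,5-tetramethyl-1,3,2-dioxaborolan-2-yl)ethyl]decahydronaphthalen-2-ol | CC1(C)OB(CC[C@@H]2[C@@]3(C)CCCC(C)(C)[C@H]3CC[C@@]2(C)O)OC1(C)C | intermediate
18 | (2E)-1-bromo-3,7-dimethylocta-2,6-diene (geranyl bromide) | CC(C)=CCC/C(C)=C/CBr | starting material
19 | trimethyl[(5E)-6,10-dimethylundeca-5,9-dien-1-yn-1-yl]silane | CC(C)=CCC/C(C)=C/CCC#C[Si](C)(C)C | intermediate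
20 | (5E)-6,10-dimethylundeca-5,9-dien-1-yne | CC(C)=CCC/C(C)=C/CCC#C | intermediate
21 | dimethyl[(1E,5E)-2,6,10-trimethylundeca-1,5,9-trien-1-yl]alumane | CC(C)=CCC/C(C)=C/CC/C(C)=C/[Al](C)C | intermediate
22 | (1E,5E)-1-iodo-2,6,10-trimethylundeca-1,5,9-triene | CC(C)=CCC/C(C)=C/CC/C(C)=C/I | intermediate
23 | (1R,2R,4aR,8aS)-2,5,5,8a-tetramethyl-1-[(3E,7E)-4,8,12-trimethyltrideca-3,7,11-trien-1-yl]decahydronaphthalen-2-ol | CC(C)=CCC/C(C)=C/CC/C(C)=C/CC[C@@H]1[C@@]2(C)CCCC(C)(C)[C@H]2CC[C@@]1(C)O | target

Total step count: 12. Longest linear sequence: 10 steps (steps 1–9 and 12).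

**Steps most likely to fail**

Step 9. The hindered secondary C9 radical, flanked by two fully substituted carbons, may take hydrogen from the silane before it adds to the vinylboronate, or may add on the α face. The fallback forms the same bond by a stereospecific ionic opening instead of a radical addition. It sets out from 16: K2CO3 in MeOH should close the trans-diaxial bromohydrin to the 8α,9α-epoxide (1aR,3aR,7aS,7bS)-1a,4,4,7a-tetramethyldecahydronaphtho[1,2-b]oxirene F1. Lithium acetylide–ethylenediamine complex in DMSO should open it at the less substituted C9 with inversion to the ethynyl carbinol (1R,2R,4aR,8aS)-1-ethynyl-2,5,5,8a-tetramethyldecahydronaphthalen-2-ol F2. Semi-hydrogenation (H2, Lindlar catalyst, quinoline) should give the vinyl carbinol (1R,2R,4aR,8aS)-1-ethenyl-2,5,5,8a-tetramethyldecahydronaphthalen-2-ol F3. Hydroboration with 9-BBN to the B-alkyl-9-borabicyclononane F4, used without isolation, and coupling with 22 (Pd(dppf)Cl2, Cs2CO3, DMF/THF/H2O) lead back to the route at 23.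

Step 8. The bromonium ion may form on the α face, water may be slow to reach the tertiary C8, or allylic bromination may compete. The fallback replaces the kinetically controlled bromonium opening by a reversible oxymercuration, which should settle on the trans-diaxial adduct. It sets out from 15: Hg(OAc)2 in THF/H2O should give the organomercurial acetoxy[(1R,2R,4aR,8aS)-2-hydroxy-2,5,5,8a-tetramethyldecahydronaphthalen-1-yl]mercury F5. Bromodemercuration (KBr, then Br2 in pyridine) returns to the route at 16; the configuration of the C9–Br bond does not matter, because step 9 passes through the C9 radical.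

Step 2. The enantiomeric purity may be eroded by incomplete face discrimination or by exo adduct (exo and endo adducts of one dienophile face lead to antipodal ketones after step 3), and the acid salt may isomerise the diene.

**Further compounds**
F1 | step 9 | (1aR,3aR,7aS,7bS)-1a,4,4,7a-tetramethyldecahydronaphtho[1,2-b]oxirene (8α,9α-epoxide) | O1[C@H]2[C@@]3(C)CCCC(C)(C)[C@H]3CC[C@@]12C
F2 | step 9 | (1R,2R,4aR,8aS)-1-ethynyl-2,5,5,8a-tetramethyldecahydronaphthalen-2-ol | C#C[C@@H]1[C@@]2(C)CCCC(C)(C)[C@H]2CC[C@@]1(C)O
F3 | step 9 | (1R,2R,4aR,8aS)-1-ethenyl-2,5,5,8a-tetramethyldecahydronaphthalen-2-ol | C=C[C@@H]1[C@@]2(C)CCCC(C)(C)[C@H]2CC[C@@]1(C)O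
F4 | step 9 | (1R,2R,4aR,8aS)-1-[2-(9-borabicyclo[3.3.1]nonan-9-yl)ethyl]-2,5,5,8a-tetramethyldecahydronaphthalen-2-ol | C(CB1C2CCCC1CCC2)[C@@H]1[C@@]2(C)CCCC(C)(C)[C@H]2CC[C@@]1(C)O
F5 | step 8 | acetoxy[(1R,2R,4aR,8aS)-2-hydroxy-2,5,5,8a-tetramethyldecahydronaphthalen-1-yl]mercury | CC(=O)O[Hg][C@@H]1[C@@]2(C)CCCC(C)(C)[C@H]2CC[C@@]1(C)O
A1 | direct plan | (±)-5,5-dimethyl-4,4a,5,6,7,8-hexahydronaphthalen-2(3H)-one | O=C1C=C2CCCC(C)(C)C2CC1
A2 | direct plan | (1R,2R,4aR,8aS)-2,5,5,8a-tetramethyl-2-(triethylsilyloxy)decahydronaphthalene-1-carbaldehyde | O=C[C@@H]1[C@@]2(C)CCCC(C)(C)[C@H]2CC[C@@]1(C)O[Si](CC)(CC)CC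
A3 | direct plan | (3E,7E)-1-[(1S,2R,4aR,8aS)-2,5,5,8a-tetramethyl-2-(triethylsilyloxy)decahydronaphthalen-1-yl]-4,8,12-trimethyltrideca-3,7,11-trien-1-ol (C11 epimers) | CC(C)=CCC/C(C)=C/CC/C(C)=C/CC(O)[C@@H]1[C@@]2(C)CCCC(C)(C)[C@H]2CC[C@@]1(C)O[Si](CC)(CC)CC
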